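## Analysis of the target

Compound 16 is a depside: two separate benzene rings joined by a single aryl ester, with no fused or bridged ring and two unbranched chains (propyl on ring A, pentyl on ring B). It has no stereocentre and no double-bond geometry, so nothing configurational has to be set or preserved. Ring A is a 2-hydroxy-4-methoxy-6-propylbenzoyl group whose carbonyl carbon is shielded on both sides by the C2 hydroxyl and the C6 propyl group. Ring B is a benzoic acid with methoxy at C2, the depside oxygen at C4 and pentyl at C6. The sensitive groups are the aryl ester (an activated ester, open to hydroxide, alkoxide, strong nucleophiles and strongly reducing conditions), the hydrogen-bonded phenol of ring A, and the electron-rich, doubly ortho-substituted acid of ring B, which can lose CO2 in hot acid. The difficulty lies in four phenolic oxygens in four different states on two resorcinol-type rings, an ester that must be made at a hindered carbonyl, and a second carboxyl group that would interfere with that esterification if present. The strategy rests on ring B C1: the carboxyl-bearing carbon lies para to the depside oxygen on C4 and between the C2 methoxy and the C6 pentyl group. Without the carboxyl carbon, ring B is 3-methoxy-5-pentylphenol (4), and C1 is the position para to its hydroxyl. An iodine atom can be placed there (5), carried through the esterification, and exchanged for the carboxyl group at the very end, so the acid never needs a protecting group.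

## Retrosynthetic reasoning

16 to 15: the oxygen–benzyl bond on ring A C2 is cut first. It is the only protecting group of the route; it keeps an acidic phenol out of the reductive key step and out of the esterification. The forward reaction has to remove it under neutral conditions that leave the depside ester and the free acid alone, which points to hydrogenolysis.

15 to 13: the bond between ring B C1 and the carboxyl carbon is cut, leaving an aryl iodide. This is the one carbon–carbon bond whose removal turns ring B into a simple derivative of 1, and it takes the acid out of every earlier step. Cutting the ester first would instead leave a hydroxy acid that needs an orthogonal ester and a late deprotection next to the depside link. The forward reaction must turn a carbon–iodine bond that is flanked on both sides into a carboxylic acid without basic or strongly nucleophilic reagents. A cathodic, nickel-mediated carboxylation meets that demand.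

13 to 5 and 11: the acyl carbon–oxygen bond of the depside ester is cut. This is the convergent cut; it gives two halves of similar size, each from a commercial 5-alkylresorcinol. The hindrance lies wholly on the acyl side, since the hydroxyl of 5 has hydrogen on both neighbouring carbons, so the forward step needs strong activation of 11, here as the acid chloride 12.

5 to 4, 2 and 1: the carbon–iodine bond is cut back to phenol 4, then the oxygen pattern is traced to symmetric 1. The iodine must enter para to the free hydroxyl and not para to the methoxy group, so the forward iodination is run on the neutral phenol under acid catalysis. The monoether 4 is reached by full methylation to 2 and removal of exactly one methyl group, which avoids a statistical monoalkylation.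

11 to 10, 9, 8 and 6: the acid is traced to the aldehyde 10, the benzyl and methyl groups are removed in turn (9, 8), and the formyl carbon is cut from ring A to give 6. The aldehyde is chosen over an ester because its hydrogen bond to the neighbouring hydroxyl in 8 distinguishes the two oxygens, and because no hindered ester has to be hydrolysed later. The forward steps are formylation ortho to the propyl group (through iminium 7), methylation of the free para hydroxyl, benzylation of the chelated one, and oxidation.

## Alternatives that were turned down

Alternative 1: Ring B would be built instead of bought. The cut runs through two ring bonds of ring B (C1–C2 and C5–C6). In the forward step the electron-rich diene A2 would add to the alkynoate A3, and the adduct would aromatise by loss of one acetal alkoxy group and the silyl group to give phenol A1. A1 would then be acylated with 12, and both benzyl groups would fall in one hydrogenolysis.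
- For it: the substitution pattern of ring B follows from the polarity of the two partners, so no electrophilic substitution has to be trusted for regiochemistry. On that point it is stronger than step 3 of the chosen route. The carboxyl carbon is present from the start, so no late carbon–carbon bond is needed.
- Against it: a beta-alkyl alkynoate is a weak dienophile and needs heat, while a ketene-acetal diene of this type is moisture-sensitive and prone to desilylation or simple Michael addition without ring closure. Both partners have to be prepared, and a ring that olivetol already provides would be assembled from small pieces.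
- Comparison: the step count is about the same. The chosen route offers instead a ring B skeleton that is in place from the first step, robust ionic steps up to the key step, and an acid that needs no benzyl ester.

Alternative 2: The ester bond and ring A would be made in one operation. Heating the dioxinone A4 would release an acylketene, the phenol A1 would trap it to give the aryl triketo ester A5, and an intramolecular aldol condensation with dehydration would close ring A to give A6. A selective methylation of the ring A hydroxyl para to the carbonyl and hydrogenolysis of the benzyl ester would finish.
- For it: it is the most convergent plan. Ketene capture is indifferent to hindrance, so it avoids the shielded acylation of step 8 altogether, and on that point it is stronger than the chosen route. Ring A needs no protecting group.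
- Against it: A4 takes several steps and is delicate. A5 is an aryl ester of a beta-keto acid, so under the base needed for the aldol closure it can expel the phenoxide again or close to a pyrone. A6 carries two free ring A hydroxyls, so a regioselective methylation is needed late, on the finished depside. A1 still has to be made, with the ring B acid protected throughout.
- Comparison: the chosen route places its one uncertain step on a stable, fully characterisable precursor (13) and reaches that precursor by standard reactions.

Alternative 3: The depside oxygen–aryl bond would be formed by a Chan–Lam-type copper-mediated coupling under air between acid 11 and the boronic acid A7, giving the tert-butyl ester A8. Acidolysis of the tert-butyl ester and hydrogenolysis of the benzyl ether would follow.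
- For it: the carboxylate oxygen is the nucleophile, so the shielded carbonyl carbon of 11 is never attacked. On hindrance it is at least as good as the acylation of the chosen route, and it uses the same acid 11.
- Against it: A7 needs the ring B acid already installed and protected, plus a separate borylation. Copper-mediated O-arylation of carboxylic acids tends to need much copper and excess boronic acid, and it competes with protodeboronation, phenol formation and biaryl coupling. Two deprotections follow, one of them acidic on an electron-rich acid that can decarboxylate.
- Comparison: it is longer and carries two uncertain steps. The chosen route uses a classical acylation of an unhindered phenol and spends its risk on a single carbon–carbon bond formation that leaves the acid free.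

Key step: step 9

Remark on the chemistry: the target has no stereocentre. The magnesium carboxylate formed in the cell of step 9 is written as its iodide salt and is protonated on acidic work-up.

## Route

Step 1
Reactants: 1 olivetol (5-pentylbenzene-1,3-diol)
Product: 2 1,3-dimethoxy-5-pentylbenzene
Conditions: MeI (2.5 equiv), K2CO3, acetone, reflux
Reagents that add atoms: iodomethane, CI
Why: Williamson ether synthesis on both phenols; exhaustive methylation avoids the statistical mixture that a direct monomethylation of the symmetric diol would give.

Step 2
Reactants: 2 1,3-dimethoxy-5-pentylbenzene
Product: 4 3-methoxy-5-pentylphenol, via sodium 3-methoxy-5-pentylphenolate 3 (not isolated)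
Conditions: NaSEt, DMF, 150 °C; then 1 M HCl
Reagents that add atoms: none
Why: Nucleophilic (SN2) O-demethylation by thiolate; once one ether is cleaved the ring is a phenolate, whose charge makes the second methyl group a much poorer electrophile, so the reaction should stop at the monoether.

Step 3
Reactants: 4 3-methoxy-5-pentylphenol
Product: 5 4-iodo-3-methoxy-5-pentylphenol
Conditions: NIS (1.0 equiv), TsOH·H2O (cat.), MeCN, 0 °C to rt
Reagents that add atoms: N-iodosuccinimide, O=C1CCC(=O)N1I
Why: Electrophilic aromatic iodination; on the neutral phenol under acid catalysis the hydroxyl is the strongest para director, so iodine should enter C4 (between methoxy and pentyl) and not the positions ortho to the hydroxyl, and one equivalent of NIS in the cold limits di-iodination.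

Step 4
Reactants: 6 5-propylresorcinol (5-propylbenzene-1,3-diol)
Product: 8 2,4-dihydroxy-6-propylbenzaldehyde, via iminium chloride 7 (not isolated)
Conditions: POCl3, DMF, 0 °C to rt; then H2O, 50 °C
Reagents that add atoms: N,N-dimethylformamide, CN(C)C=O; water, O
Why: Vilsmeier–Haack formylation; as is usual for 5-alkylresorcinols the chloroiminium ion attacks the carbon next to the alkyl group (para to one hydroxyl, ortho to the other) and not the carbon between the two hydroxyls, and water hydrolyses iminium 7 to the aldehyde.

Step 5
Reactants: 8 2,4-dihydroxy-6-propylbenzaldehyde
Product: 9 2-hydroxy-4-methoxy-6-propylbenzaldehyde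
Conditions: MeI (1.1 equiv), K2CO3 (1.1 equiv), acetone, rt to 40 °C
Reagents that add atoms: iodomethane, CI
Why: Williamson etherification; the C2 hydroxyl is locked in a hydrogen bond to the aldehyde and is the poorer nucleophile, so one equivalent of MeI with a weak base should methylate the C4 hydroxyl selectively.

Step 6
Reactants: 9 2-hydroxy-4-methoxy-6-propylbenzaldehyde
Product: 10 2-(benzyloxy)-4-methoxy-6-propylbenzaldehyde
Conditions: BnBr, K2CO3, DMF, 60 °C
Reagents that add atoms: benzyl bromide, BrCc1ccccc1
Why: Williamson benzylation of the remaining chelated hydroxyl, which needs a polar solvent and warming; the benzyl ether removes the acidic proton before the reductive key step and comes off by hydrogenolysis at the end.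

Step 7
Reactants: 10 2-(benzyloxy)-4-methoxy-6-propylbenzaldehyde
Product: 11 2-(benzyloxy)-4-methoxy-6-propylbenzoic acid
Conditions: NaClO2, NaH2PO4, 2-methyl-2-butene (excess), t-BuOH/H2O, rt
Reagents that add atoms: sodium chlorite, [Na+].[O-]Cl=O
Why: Pinnick oxidation; chlorous acid oxidises the hindered, electron-rich aldehyde without touching the benzyl ether, and the excess alkene traps the hypochlorous acid that would otherwise chlorinate the ring.

Step 8
Reactants: 11 2-(benzyloxy)-4-methoxy-6-propylbenzoic acid; 5 4-iodo-3-methoxy-5-pentylphenol
Product: 13 4-iodo-3-methoxy-5-pentylphenyl 2-(benzyloxy)-4-methoxy-6-propylbenzoate, via acid chloride 12 (not isolated)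
Conditions: (COCl)2, DMF (cat.), CH2Cl2, 0 °C to rt, concentrate; then 5, Et3N, DMAP (cat.), CH2Cl2, 0 °C to rt
Reagents that add atoms: none
Why: Acid chloride formation followed by DMAP-catalysed acylation of a phenol; the hydroxyl of 5 has hydrogen on both neighbouring carbons, so all the hindrance is on the acyl side and is met by the reactive acyl chloride, while the aryl iodide and the ethers are inert.

Step 9
Reactants: 13 4-iodo-3-methoxy-5-pentylphenyl 2-(benzyloxy)-4-methoxy-6-propylbenzoate
Product: 15 4-{[2-(benzyloxy)-4-methoxy-6-propylbenzoyl]oxy}-2-methoxy-6-pentylbenzoic acid, via iodomagnesium carboxylate 14 (not isolated)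
Conditions: NiBr2(2,2'-bipyridine) (10 mol %), Bu4NBF4, CO2 (1 atm), dry DMF, Mg anode, carbon-fibre cathode, undivided cell, constant current (about 2.2 F/mol), 10–20 °C; then cold 1 M HCl
Reagents that add atoms: carbon dioxide, O=C=O
Why: The cathode reduces the divalent nickel bipyridine complex to zerovalent nickel, which inserts into the weak carbon–iodine bond of 13 to give an arylnickel iodide. A further one-electron reduction gives a monovalent arylnickel species that takes up CO2 at the nickel–carbon bond, forming the bond from ring B C1 to the carboxyl carbon. Magnesium ions from the dissolving anode take over the carboxylate as 14, the nickel is reduced back into the cycle, and acid work-up frees 15. The closest known reaction type is the nickel-bipyridine-catalysed electroreductive carboxylation of aryl halides with CO2 in an undivided cell with a sacrificial magnesium anode. No ring is closed and no stereocentre is formed. The step needs chemoselectivity for the carbon–iodine bond over the acyl carbon–oxygen bond of the depside ester, over replacement of iodine by hydrogen and over biaryl coupling. The nickel mediator should work at a potential well positive of that needed to reduce an aryl benzoate, the dry aprotic medium and the benzyl cap on the ring A phenol leave no proton source for the aryl-nickel species, and the two ortho substituents disfavour coupling of two aryl groups at nickel. The magnesium carboxylate is too weak a nucleophile to attack the hindered depside ester.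

Step 10
Reactants: 15 4-{[2-(benzyloxy)-4-methoxy-6-propylbenzoyl]oxy}-2-methoxy-6-pentylbenzoic acid
Product: 16 4-[(2-hydroxy-4-methoxy-6-propylbenzoyl)oxy]-2-methoxy-6-pentylbenzoic acid (CNP0522224.0)
Conditions: H2 (1 atm), 10% Pd/C, EtOAc, rt
Reagents that add atoms: none
Why: Catalytic hydrogenolysis of the benzyl aryl ether; the aryl ester, the free acid and both arenes should not be reduced under these mild neutral conditions, and no halogen remains that could be lost.

## Compound list

1 | olivetol (5-pentylbenzene-1,3-diol) | CCCCCc1cc(O)cc(O)c1 | starting material
2 | 1,3-dimethoxy-5-pentylbenzene | CCCCCc1cc(OC)cc(OC)c1 | intermediate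
3 | sodium 3-methoxy-5-pentylphenolate | CCCCCc1cc([O-])cc(OC)c1.[Na+] | intermediate
4 | 3-methoxy-5-pentylphenol | CCCCCc1cc(O)cc(OC)c1 | intermediate
5 | 4-iodo-3-methoxy-5-pentylphenol | CCCCCc1cc(O)cc(OC)c1I | intermediate
6 | 5-propylresorcinol (5-propylbenzene-1,3-diol) | CCCc1cc(O)cc(O)c1 | starting material
7 | [(2,4-dihydroxy-6-propylphenyl)methylidene]dimethyliminium chloride | CCCc1cc(O)cc(O)c1C=[N+](C)C.[Cl-] | intermediate
8 | 2,4-dihydroxy-6-propylbenzaldehyde | CCCc1cc(O)cc(O)c1C=O | intermediate
9 | 2-hydroxy-4-methoxy-6-propylbenzaldehyde | CCCc1cc(OC)cc(O)c1C=O | intermediate
10 | 2-(benzyloxy)-4-methoxy-6-propylbenzaldehyde | CCCc1cc(OC)cc(OCc2ccccc2)c1C=O | intermediate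
11 | 2-(benzyloxy)-4-methoxy-6-propylbenzoic acid | CCCc1cc(OC)cc(OCc2ccccc2)c1C(=O)O | intermediate
12 | 2-(benzyloxy)-4-methoxy-6-propylbenzoyl chloride | CCCc1cc(OC)cc(OCc2ccccc2)c1C(=O)Cl | intermediate
13 | 4-iodo-3-methoxy-5-pentylphenyl 2-(benzyloxy)-4-methoxy-6-propylbenzoate | CCCCCc1cc(OC(=O)c2c(OCc3ccccc3)cc(OC)cc2CCC)cc(OC)c1I | intermediate
14 | iodomagnesium 4-{[2-(benzyloxy)-4-methoxy-6-propylbenzoyl]oxy}-2-methoxy-6-pentylbenzoate | CCCCCc1cc(OC(=O)c2c(OCc3ccccc3)cc(OC)cc2CCC)cc(OC)c1C(=O)[O-].[Mg+2].[I-] | intermediate
15 | 4-{[2-(benzyloxy)-4-methoxy-6-propylbenzoyl]oxy}-2-methoxy-6-pentylbenzoic acid | CCCCCc1cc(OC(=O)c2c(OCc3ccccc3)cc(OC)cc2CCC)cc(OC)c1C(=O)O | intermediate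
16 | 4-[(2-hydroxy-4-methoxy-6-propylbenzoyl)oxy]-2-methoxy-6-pentylbenzoic acid | CCCCCc1cc(OC(=O)c2c(O)cc(OC)cc2CCC)cc(OC)c1C(=O)O | target

## Step count and least certain steps

Total step count: 10. Longest linear sequence: 7 steps (steps 4, 5, 6, 7, 8, 9, 10, from 6 to 16); the ring B branch (steps 1 to 3) joins at step 8.

Step 9 (key step). The most likely failure is replacement of iodine by hydrogen, through protonation or hydrogen abstraction at the aryl-nickel or aryl radical stage, because CO2 uptake at a carbon flanked by methoxy and pentyl may be slow. A second risk is reductive cleavage of the depside ester if the cathode potential drifts negative once the catalyst stops turning over. Fallback: from 13, iodine–magnesium exchange with i-PrMgCl·LiCl in THF at −40 to −20 °C, helped by the ortho methoxy group, should give the arylmagnesium chloride F1. Passing dry CO2 through the cold solution should give the chloromagnesium carboxylate F2, and cold dilute HCl returns the route to 15. The depside ester is a benzoate with two ortho substituents and should resist addition of the Grignard reagents at these temperatures.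

Step 3. The most likely failure is poor regioselectivity: iodination at the carbon ortho to the hydroxyl and para to the methoxy group competes, because both positions are activated by one oxygen in the para and one in the ortho relationship, and a second iodination can follow. Fallback: from 4, azo coupling of the phenolate with benzenediazonium chloride in aqueous NaOH at 0 °C, which strongly prefers the position para to the phenolate oxygen, should give (E)-3-methoxy-5-pentyl-4-(phenyldiazenyl)phenol F3. Reductive cleavage with Na2S2O4 in aqueous ethanol should give 4-amino-3-methoxy-5-pentylphenol F4. Diazotisation with NaNO2 in cold dilute H2SO4 gives 4-hydroxy-2-methoxy-6-pentylbenzenediazonium hydrogensulfate F5, which KI converts into 5 (Sandmeyer-type iodination).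

Step 8. The most likely failure is sluggish acylation, since the carbonyl carbon of 12 lies between two ortho substituents and addition–elimination is slow. Loss of the neighbouring benzyl group during acid chloride formation, by attack of chloride on the activated ether, is a second risk. Fallback: from 11 and 5, treatment with trifluoroacetic anhydride in toluene at room temperature should give 2-(benzyloxy)-4-methoxy-6-propylbenzoic trifluoroacetic anhydride F6. For an electron-rich, hindered acid this ionises to a linear acylium ion, which the phenol 5 captures to give 13. The mechanism changes from attack on a shielded tetrahedral centre to capture of an unhindered cation, and no chloride is present.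

## Further compounds

F1 | step 9 | chloro{4-[(2-(benzyloxy)-4-methoxy-6-propylbenzoyl)oxy]-2-methoxy-6-pentylphenyl}magnesium | CCCCCc1cc(OC(=O)c2c(OCc3ccccc3)cc(OC)cc2CCC)cc(OC)c1[Mg]Cl
F2 | step 9 | chloromagnesium 4-{[2-(benzyloxy)-4-methoxy-6-propylbenzoyl]oxy}-2-methoxy-6-pentylbenzoate | CCCCCc1cc(OC(=O)c2c(OCc3ccccc3)cc(OC)cc2CCC)cc(OC)c1C(=O)[O-].[Mg+2].[Cl-]
F3 | step 3 | (E)-3-methoxy-5-pentyl-4-(phenyldiazenyl)phenol | CCCCCc1cc(O)cc(OC)c1/N=N/c1ccccc1
F4 | step 3 | 4-amino-3-methoxy-5-pentylphenol | CCCCCc1cc(O)cc(OC)c1N
F5 | step 3 | 4-hydroxy-2-methoxy-6-pentylbenzenediazonium hydrogensulfate | CCCCCc1cc(O)cc(OC)c1[N+]#N.OS(=O)(=O)[O-]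
F6 | step 8 | 2-(benzyloxy)-4-methoxy-6-propylbenzoic trifluoroacetic anhydride | CCCc1cc(OC)cc(OCc2ccccc2)c1C(=O)OC(=O)C(F)(F)F
A1 | alternative 1 | benzyl 4-hydroxy-2-methoxy-6-pentylbenzoate | CCCCCc1cc(O)cc(OC)c1C(=O)OCc1ccccc1
A2 | alternative 1 | 1,1-dimethoxy-3-(trimethylsilyloxy)buta-1,3-diene | COC(OC)=CC(=C)O[Si](C)(C)C
A3 | alternative 1 | benzyl oct-2-ynoate | CCCCCC#CC(=O)OCc1ccccc1
A4 | alternative 2 | 6-(2,4-dioxoheptyl)-2,2-dimethyl-4H-1,3-dioxin-4-one | CCCC(=O)CC(=O)CC1=CC(=O)OC(C)(C)O1
A5 | alternative 2 | benzyl 2-methoxy-6-pentyl-4-[(3,5,7-trioxodecanoyl)oxy]benzoate | CCCCCc1cc(OC(=O)CC(=O)CC(=O)CC(=O)CCC)cc(OC)c1C(=O)OCc1ccccc1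
A6 | alternative 2 | benzyl 4-[(2,4-dihydroxy-6-propylbenzoyl)oxy]-2-methoxy-6-pentylbenzoate | CCCCCc1cc(OC(=O)c2c(O)cc(O)cc2CCC)cc(OC)c1C(=O)OCc1ccccc1
A7 | alternative 3 | [4-(tert-butoxycarbonyl)-3-methoxy-5-pentylphenyl]boronic acid | CCCCCc1cc(B(O)O)cc(OC)c1C(=O)OC(C)(C)C
A8 | alternative 3 | tert-butyl 4-{[2-(benzyloxy)-4-methoxy-6-propylbenzoyl]oxy}-2-methoxy-6-pentylbenzoate | CCCCCc1cc(OC(=O)c2c(OCc3ccccc3)cc(OC)cc2CCC)cc(OC)c1C(=O)OC(C)(C)C
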